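## The problem

Target 22 is a monocyclic 2,3,4-trisubstituted tetrahydrofuran. C2 carries a 3-hydroxy-4-methoxyphenyl group, C3 a hydroxymethyl group, C4 a 3-hydroxy-4-methoxybenzoyl group, and C5 is an unsubstituted CH2 next to O1. The three contiguous stereocenters are (2S,3R,4S) and all-trans. No chiral starting material offers itself, so one center must be set by a catalyst and the others derived from it. C4 is α to the aryl ketone and can be equilibrated, and because the all-trans array is the least crowded, C2 and C3 can dictate C4 thermodynamically. C2 is a benzylic ether carbon that base cannot correct, so it must be right from the start, and C3 has to be placed relative to it. The fragile points are the benzylic C2–O1 bond (its para-methoxy group makes it prone to acid ionization and to hydrogenolysis), the β-alkoxy ketone (O1 is β to the carbonyl through C5 and can leave by elimination), the aryl ketone under reducing conditions, and two phenols. The enabling feature is that O1, C2, C3, the ketone carbon, C4 and C5 spell out a 2-aryl-3-alkyl-tetrahydropyran-4-one (compound 9) whose ring carbonyl carbon is the exocyclic ketone carbon of 22. C2 can then come from a catalytic carbonyl cycloaddition, C3 from enolate chemistry beside that carbonyl, and a 1,2-shift of C3 can push the carbonyl carbon out of the ring, turning the oxane into the tetrahydrofuran.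

## Retrosynthesis

**22 from 21.** The last bonds cut are the three O–Si bonds of the fully silylated ketone 21 (two aryl triisopropylsilyl ethers, one primary tert-butyldimethylsilyl ether). Silyl ethers are preferred to benzyl ethers because debenzylation would need hydrogenolysis, which also threatens the activated benzylic C2–O1 bond and the aryl ketone, or a Lewis acid, which ionizes C2. The forward step only has to be mild and near neutral.

**21 from 20.** No bond is cut; the C4 configuration is relaxed, so 21 comes from ketone 20 as a pair of C4 epimers. The correction is placed at the ketone and not at amide 15 because the ketone α-hydrogen is acidic enough for a mild amidine base. The forward step needs the all-trans isomer to dominate at equilibrium and the ring to stay closed.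

**20 from 15 and 18.** The bond between the ketone carbon and its aryl group is cut, giving N-methoxy-N-methylamide 15 and aryllithium 18; 18 comes from bromide 17 and so from phenol 16. This cut uses the second aryl building block of the same type and a ketone synthesis that stops cleanly, since adduct 19 holds until the quench. The opposite cut, an acyl anion onto C4, has no comparable precedent.

**15 from 12 and 13 (key disconnection).** Amide 15 is traced to ketene 14 and amine 13, and 14 to diazo ketone 12 by reversing a 1,2-shift: the C3–C4 bond is cut and C3 is re-attached to the carbonyl carbon, which re-enters the ring. Closing the ring by C–O bond formation at C2 would create the benzylic center late and under ionizing conditions; here the ring oxygen and C2 are in place from the start. The precursor 12 has two stereocenters instead of three and is a six-membered ring open to cycloaddition and enolate chemistry. The forward step must lose N2 in concert with migration, keep the C3 configuration, and trap the ketene with 13. It is not asked to control C4, so 15 is expected as an epimeric pair.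

**12 from 9.** The C5=N2 bond is cut, leading to ketone 9 by way of enolate 10 and trifluoroacetyl ketone 11. The forward reaction must activate the C5 methylene and leave the C3 methine, with its configuration and β-silyloxy group, alone. Kinetic deprotonation by a hindered amide base should do this.

**9 from 8, 7 and 5.** Ketone 9 comes from enone 8 by conjugate reduction of C5=C6, 8 from alcohol 7 by silylation, and 7 from dihydropyranone 5 by cutting the C3–CH2OH bond. The side chain is introduced at the enone stage because 5 has only one enolizable position (C3), so dienolate 6 forms without regiochemical choice; the saturated ketone would offer two methylene groups. The forward step needs the one-carbon electrophile to approach anti to the C2 aryl group; the trans isomer is also the more stable one.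

**5 from 2 and 3.** The C2–C3 and O1–C6 bonds are cut, giving aryl aldehyde 2 and siloxy diene 3; 2 is the silyl ether of isovanillin 1. This is the only step that creates absolute configuration. It proceeds through aldol adduct 4 and relies on a chiral titanium–binaphtholate catalyst, a well-established system for aromatic aldehydes.

## Roads not taken

**Alternative 1:** Both aryl–carbon bonds are cut at once, C2–aryl and ketone carbon–aryl. This leads back to aryllithium A3, used twice, and to the trans-disubstituted butyrolactone A2 carrying the protected hydroxymethyl group and an N-methoxy-N-methylamide. Forward, two equivalents of A3 would add once to the lactone carbonyl and once to the amide to give keto lactol A1, and the lactol would then be reduced to the cyclic ether.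
- Merits: it is the most convergent of the four plans, it exploits the identical substitution of the two arenes, C3 and C4 are already trans in a small lactone, and it is several steps shorter than the chosen route.
- Weak points: C2 would be created by hydride delivery to a 2-aryl oxocarbenium ion flanked by the C3 side chain. Hydride should enter anti to that side chain, which puts the aryl group cis to it, the wrong relationship. The silane/Lewis acid conditions also reduce electron-rich aryl ketones and dehydrate 2-aryl lactols to dihydrofurans. The lactone adduct is not chelation-stabilized and can open to a ketone that takes a further aryllithium, and C3–H of A2 is acidic with a β-alkoxy leaving group.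
- Comparison: in step count Alternative 1 is clearly better. Against that the chosen plan sets C2 first, by a catalyst, and never forms or reduces anything at C2 afterwards.

**Alternative 2:** The bond between C3 and the hydroxymethyl carbon is cut. The carbon would come from the (bromomethyl)dimethylsilyl ether A5 of a 2-aryl-2,5-dihydrofuran whose C4 bears the aryl carbinol. A Bu3SnH chain would generate the silylmethyl radical, which adds to C3 in the 6-endo mode and gives the cis-fused siloxane A4; oxidative C–Si cleavage and oxidation of the benzylic carbinol would follow.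
- Merits: delivery is intramolecular, so attack at C3 anti to the C2 aryl group should give the 2,3-trans relationship reliably, with no enolate next to a leaving group, and the hydroxymethyl group arrives masked. In this respect it is better than the aldol step of the chosen route, whose dienolate 6 is its weakest intermediate.
- Weak points: hydrogen transfer to the ring-fusion radical gives the cis fusion, so C4 comes out wrong and must be epimerized after oxidation, just as in the chosen plan. 5-exo closure at C4 competes with the 6-endo closure. The carbinol carbon is an extra stereocenter that is later destroyed, and the secondary benzylic alcohol must be oxidized beside a primary one. A5 is an enantiopure 2-aryl-2,5-dihydrofuran one oxidation away from a furan, and its synthesis would be at least as long as that of 12. Stoichiometric tin is a further cost.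
- Comparison: the chosen plan sets against the better C3 control its short access to 12 from two commercial compounds and a C3 that stays correctable by equilibration in the pyranone.

**Alternative 3:** Two ring bonds, C2–C3 and C4–C5, are cut in one cascade. Acetal A7, from the aryl aldehyde and an (E)-5-(benzyloxy)pent-3-ene-1,2-diol, would be ionized by SnCl4. The alkene attacks the oxocarbenium ion (Prins step) and the ring CH2 then shifts to the new cationic center (pinacol step), contracting a transient oxane to aldehyde A6.
- Merits: on paper this is the most economical plan. One operation would build the ring, two C–C bonds and all three stereocenters in the all-trans array from a single carbinol center that is consumed, and C4 would need no separate equilibration.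
- Weak points: the alkene is 1,2-disubstituted and carries an inductively withdrawing allylic ether, so the Prins step must generate a secondary, unstabilized cation at C4. The para-alkoxyaryl group makes the oxocarbenium ion a weak electrophile and the benzylic C–O bonds reversible, which invites oxonia-Cope scrambling and erosion of C2. The carbinol carbon must bear a hydrogen to end as an aldehyde, and that hydrogen can shift in place of the ring carbon to give a pyran-3-one. The aldehyde also needs two steps (aryl addition, oxidation) where amide 15 needs one.
- Comparison: the chosen plan is two to three steps longer and sets the stereocenters one at a time, but each of its steps is a known reaction on a known substrate class, and its key step has no ionic intermediate at the benzylic carbon.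

Key step: step 7

Convention: ArT = 4-methoxy-3-(triisopropylsilyloxy)phenyl, TBS = tert-butyldimethylsilyl, TIPS = triisopropylsilyl; tetrahydrofurans are numbered as in the target (O1, C2 aryl, C3 CH2O, C4 acyl, C5).

Assumption: the (S)-BINOL/Ti(OiPr)4 catalyst is taken to direct the diene to the Si face of aldehyde 2, as with other aromatic aldehydes, giving (S)-5; if the sense proves opposite, (R)-BINOL is used and nothing else changes.

## Route

Step 1
Reactants: 1 isovanillin (3-hydroxy-4-methoxybenzaldehyde)
Product: 2 4-methoxy-3-(triisopropylsilyloxy)benzaldehyde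
Conditions: i-Pr3SiCl, imidazole, DMF, rt
Reagents that add atoms: triisopropylsilyl chloride, CC(C)[Si](Cl)(C(C)C)C(C)C
Why: Standard silylation of a phenol with a silyl chloride and imidazole; the bulky aryl silyl ether tolerates the enolate, hydride, aryllithium and amidine steps ahead and leaves with fluoride at the end.

Step 2
Reactants: 2 4-methoxy-3-(triisopropylsilyloxy)benzaldehyde; 3 (E)-1-methoxy-3-(trimethylsilyloxy)buta-1,3-diene
Product: 5 (S)-2-ArT-2,3-dihydro-4H-pyran-4-one, via Mukaiyama aldol adduct 4 (not isolated)
Conditions: (S)-BINOL (20 mol %), Ti(OiPr)4 (10 mol %), 4 Å MS, Et2O, −20 °C; then CF3CO2H, CH2Cl2, 0 °C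
Reagents that add atoms: none
Why: Catalytic enantioselective Mukaiyama aldol addition of the siloxy diene to the aldehyde, then acid-induced cyclization with loss of methanol and the silyl group (a formal hetero-Diels–Alder reaction of the Keck type, established for aromatic aldehydes). C2 is set by the chiral titanium binaphtholate, which should expose the Si face of the coordinated aldehyde to the diene terminus and give the S configuration.

Step 3
Reactants: 5 (S)-2-ArT-2,3-dihydro-4H-pyran-4-one
Product: 7 (2S,3R)-3-(hydroxymethyl)-2-ArT-2,3-dihydro-4H-pyran-4-one (2,3-trans), via lithium dienolate 6 (not isolated)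
Conditions: LiN(iPr)2 (1.1 equiv), THF, −78 °C; CH2O (gas from cracked paraformaldehyde), −78 °C; aq NH4Cl
Reagents that add atoms: formaldehyde, C=O
Why: Kinetic α'-deprotonation of the cyclic vinylogous ester (its only enolizable position) and crossed aldol addition of the dienolate to monomeric formaldehyde. The electrophile should approach C3 anti to the neighboring C2 aryl group, giving the trans (3R) isomer, which is also the thermodynamically preferred one.

Step 4
Reactants: 7 (2S,3R)-3-(hydroxymethyl)-2-ArT-2,3-dihydro-4H-pyran-4-one
Product: 8 (2S,3R)-3-[(tert-butyldimethylsilyloxy)methyl]-2-ArT-2,3-dihydro-4H-pyran-4-one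
Conditions: t-BuMe2SiCl, imidazole, DMF, 0 °C → rt
Reagents that add atoms: tert-butyldimethylsilyl chloride, CC(C)(C)[Si](C)(C)Cl
Why: Standard silylation of a primary alcohol under mild base; it blocks retro-aldol and dehydration of the β-hydroxy ketone and installs a group that leaves together with the aryl silyl ethers.

Step 5
Reactants: 8 (2S,3R)-3-[(tert-butyldimethylsilyloxy)methyl]-2-ArT-2,3-dihydro-4H-pyran-4-one
Product: 9 (2S,3R)-3-[(tert-butyldimethylsilyloxy)methyl]-2-ArT-tetrahydro-4H-pyran-4-one
Conditions: LiBH(s-Bu)3 (1.1 equiv), THF, −78 °C; aq NH4Cl
Reagents that add atoms: none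
Why: Conjugate (1,4) hydride addition of the hindered trialkylborohydride to the vinylogous ester, a known reduction of 2,3-dihydro-4H-pyran-4-ones; the resulting enolate is protonated on work-up and C2 and C3 are not touched.

Step 6
Reactants: 9 (2S,3R)-3-[(tert-butyldimethylsilyloxy)methyl]-2-ArT-tetrahydro-4H-pyran-4-one
Product: 12 (2S,3R)-3-[(tert-butyldimethylsilyloxy)methyl]-5-diazo-2-ArT-tetrahydro-4H-pyran-4-one, via lithium enolate 10 (not isolated), via trifluoroacetyl ketone 11 (not isolated)
Conditions: LiN(SiMe3)2 (1.1 equiv), THF, −78 °C; CF3CO2CH2CF3, −78 °C; 5% HCl work-up; then MeSO2N3, Et3N, H2O (1 equiv), MeCN, rt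
Reagents that add atoms: methanesulfonyl azide, CS(=O)(=O)N=[N+]=[N-]; 2,2,2-trifluoroethyl trifluoroacetate, O=C(OCC(F)(F)F)C(F)(F)F (its trifluoroacetyl group is carried only by intermediate 11)
Why: Detrifluoroacetylative diazo transfer (Danheiser procedure): the hindered amide base takes a proton from the open C5 methylene rather than the flanked C3 methine, Claisen acylation activates that carbon, and the sulfonyl azide transfers N2 with loss of the trifluoroacetyl group. C3 is never enolized, so its configuration and the β-silyloxy group are preserved.

Step 7
Reactants: 12 (2S,3R)-3-[(tert-butyldimethylsilyloxy)methyl]-5-diazo-2-ArT-tetrahydro-4H-pyran-4-one; 13 N,O-dimethylhydroxylamine (free base)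
Product: 15 (2S,3R)-3-[(tert-butyldimethylsilyloxy)methyl]-N-methoxy-2-ArT-N-methyltetrahydrofuran-4-carboxamide (both C4 epimers), via ketene 14 (not isolated)
Conditions: hν (365 nm), 13 (5 equiv), degassed MeCN, 0–10 °C
Reagents that add atoms: none
Why: Photochemical Wolff rearrangement with amine capture, the known ring contraction of cyclic 2-diazo ketones. Excitation expels N2 while C3 shifts from the carbonyl carbon to the diazo carbon; the ring holds C=O and C=N2 s-cis, so loss of nitrogen and the 1,2-shift should be concerted, leaving no free carbene to insert or to take a hydrogen from C6. The tetrahydrofuran is thus formed not by a cyclization but by contraction of the oxane: the former carbonyl carbon leaves the ring as the ketene carbon of 14 and the new C3–C4 bond closes the five-membered ring. C3 migrates with retention, so the 2,3-trans relationship built in the pyranone is carried over unchanged. Amine 13 adds to the ketene and the amide enol tautomerizes by protonation at C4; this creates the third stereocenter under kinetic control, probably mainly anti to the C3 side chain (3,4-cis), and neither epimer is a loss because C4 is equilibrated in step 10. Only C3 can migrate, since the other substituent of the carbonyl carbon is the diazo carbon itself, so the regiochemistry of the contraction rests on the position of the diazo group secured in step 6. Light of 365 nm excites only the diazo ketone, the silyl ethers are inert to light and amine, and the amide formed stops the aryllithium of step 9 at the ketone.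

Step 8
Reactants: 16 5-bromo-2-methoxyphenol
Product: 17 (5-bromo-2-methoxyphenoxy)triisopropylsilane
Conditions: i-Pr3SiCl, imidazole, DMF, rt
Reagents that add atoms: triisopropylsilyl chloride, CC(C)[Si](Cl)(C(C)C)C(C)C
Why: Phenol silylation as in step 1; the silyloxy group is meta to bromine, so the derived aryllithium has no ortho silyl ether to rearrange.

Step 9
Reactants: 17 (5-bromo-2-methoxyphenoxy)triisopropylsilane; 15 (2S,3R)-3-[(tert-butyldimethylsilyloxy)methyl]-N-methoxy-2-ArT-N-methyltetrahydrofuran-4-carboxamide (both C4 epimers)
Product: 20 {(2S,3R)-3-[(tert-butyldimethylsilyloxy)methyl]-2-ArT-tetrahydrofuran-4-yl}(ArT)methanone (both C4 epimers), via aryllithium 18 (not isolated), via tetrahedral adduct 19 (not isolated)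
Conditions: 17 (1.6 equiv), n-BuLi (1.5 equiv), THF, −78 °C; then 15, −78 → −40 °C; aq NH4Cl
Reagents that add atoms: none
Why: Bromine–lithium exchange and addition of the aryllithium to the N-methoxy-N-methylamide (Weinreb ketone synthesis); the chelated tetrahedral adduct survives until the quench, so only one aryl group is taken up. C4 is not controlled here and both epimers converge in the next step.

Step 10
Reactants: 20 {(2S,3R)-3-[(tert-butyldimethylsilyloxy)methyl]-2-ArT-tetrahydrofuran-4-yl}(ArT)methanone (both C4 epimers)
Product: 21 {(2S,3R,4S)-3-[(tert-butyldimethylsilyloxy)methyl]-2-ArT-tetrahydrofuran-4-yl}(ArT)methanone (all-trans)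
Conditions: DBU (0.5 equiv), toluene, rt → 40 °C
Reagents that add atoms: none
Why: Base-mediated epimerization α to the aryl ketone through the enolate under thermodynamic control; the all-trans isomer, with the aroyl group trans to the C3 side chain, should dominate at equilibrium, and any residual epimer can be separated and resubmitted. Ring opening by β-elimination of O1 needs the C5–O1 bond to align with the exocyclic enolate (the reverse of a 5-endo closure) and should be slow.

Step 11
Reactants: 21 {(2S,3R,4S)-3-[(tert-butyldimethylsilyloxy)methyl]-2-ArT-tetrahydrofuran-4-yl}(ArT)methanone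
Product: 22 (3-hydroxy-4-methoxyphenyl)[(2S,3R,4S)-2-(3-hydroxy-4-methoxyphenyl)-3-(hydroxymethyl)tetrahydrofuran-4-yl]methanone (all-trans; by IUPAC ring numbering the (3S,4R,5S)-tetrahydrofuran-3-yl ketone)
Conditions: Bu4NF (4 equiv), AcOH (4 equiv), THF, 0 °C → rt
Reagents that add atoms: none
Why: Fluoride cleavage of the two aryl silyl ethers and the primary silyl ether; the acetic acid buffer keeps the medium near neutral, so no phenoxide sits beside the β-alkoxy ketone and the C4 and benzylic C2 centers are not disturbed.

## Compound list

1 | isovanillin (3-hydroxy-4-methoxybenzaldehyde) | COc1ccc(C=O)cc1O | starting material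
2 | 4-methoxy-3-(triisopropylsilyloxy)benzaldehyde | COc1ccc(C=O)cc1O[Si](C(C)C)(C(C)C)C(C)C | intermediate
3 | (E)-1-methoxy-3-(trimethylsilyloxy)buta-1,3-diene | CO/C=C/C(=C)O[Si](C)(C)C | starting material
4 | (S,E)-1-methoxy-5-ArT-5-(trimethylsilyloxy)pent-1-en-3-one, Mukaiyama aldol adduct formed in the flask | CO/C=C/C(=O)C[C@H](O[Si](C)(C)C)c1ccc(OC)c(O[Si](C(C)C)(C(C)C)C(C)C)c1 | intermediate
5 | (S)-2-ArT-2,3-dihydro-4H-pyran-4-one | O=C1C=CO[C@H](c2ccc(OC)c(O[Si](C(C)C)(C(C)C)C(C)C)c2)C1 | intermediate
6 | lithium (S)-2-ArT-2H-pyran-4-olate, dienolate of 5 formed in the flask | [Li]OC1=C[C@@H](c2ccc(OC)c(O[Si](C(C)C)(C(C)C)C(C)C)c2)OC=C1 | intermediate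
7 | (2S,3R)-3-(hydroxymethyl)-2-ArT-2,3-dihydro-4H-pyran-4-one (2,3-trans) | O=C1C=CO[C@H](c2ccc(OC)c(O[Si](C(C)C)(C(C)C)C(C)C)c2)[C@H]1CO | intermediate
8 | (2S,3R)-3-[(tert-butyldimethylsilyloxy)methyl]-2-ArT-2,3-dihydro-4H-pyran-4-one | O=C1C=CO[C@H](c2ccc(OC)c(O[Si](C(C)C)(C(C)C)C(C)C)c2)[C@H]1CO[Si](C)(C)C(C)(C)C | intermediate
9 | (2S,3R)-3-[(tert-butyldimethylsilyloxy)methyl]-2-ArT-tetrahydro-4H-pyran-4-one | O=C1CCO[C@H](c2ccc(OC)c(O[Si](C(C)C)(C(C)C)C(C)C)c2)[C@H]1CO[Si](C)(C)C(C)(C)C | intermediate
10 | lithium C4–C5 enolate of 9 (C2 and C3 as in 9), formed in the flask | [Li]OC1=CCO[C@H](c2ccc(OC)c(O[Si](C(C)C)(C(C)C)C(C)C)c2)[C@H]1CO[Si](C)(C)C(C)(C)C | intermediate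
11 | 5-(trifluoroacetyl) derivative of 9 (C2 and C3 as in 9; C5 enolizable), carried on crude | O=C1C(C(=O)C(F)(F)F)CO[C@H](c2ccc(OC)c(O[Si](C(C)C)(C(C)C)C(C)C)c2)[C@H]1CO[Si](C)(C)C(C)(C)C | intermediate
12 | (2S,3R)-3-[(tert-butyldimethylsilyloxy)methyl]-5-diazo-2-ArT-tetrahydro-4H-pyran-4-one | O=C1C(=[N+]=[N-])CO[C@H](c2ccc(OC)c(O[Si](C(C)C)(C(C)C)C(C)C)c2)[C@H]1CO[Si](C)(C)C(C)(C)C | intermediate
13 | N,O-dimethylhydroxylamine | CNOC | starting material
14 | (2S,3R)-3-[(tert-butyldimethylsilyloxy)methyl]-2-ArT-4-(oxomethylidene)tetrahydrofuran, ketene formed in the flask | O=C=C1CO[C@H](c2ccc(OC)c(O[Si](C(C)C)(C(C)C)C(C)C)c2)[C@H]1CO[Si](C)(C)C(C)(C)C | intermediate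
15 | (2S,3R)-3-[(tert-butyldimethylsilyloxy)methyl]-N-methoxy-2-ArT-N-methyltetrahydrofuran-4-carboxamide, both C4 epimers | CON(C)C(=O)C1CO[C@H](c2ccc(OC)c(O[Si](C(C)C)(C(C)C)C(C)C)c2)[C@H]1CO[Si](C)(C)C(C)(C)C | intermediate
16 | 5-bromo-2-methoxyphenol | COc1ccc(Br)cc1O | starting material
17 | (5-bromo-2-methoxyphenoxy)triisopropylsilane | COc1ccc(Br)cc1O[Si](C(C)C)(C(C)C)C(C)C | intermediate
18 | [4-methoxy-3-(triisopropylsilyloxy)phenyl]lithium, formed in the flask | [Li]c1ccc(OC)c(O[Si](C(C)C)(C(C)C)C(C)C)c1 | intermediate
19 | lithium alkoxide of the N-methoxy-N-methyl hemiaminal from 15 and 18 (tetrahedral adduct, C4 and hemiaminal carbon undefined), formed in the flask | CON(C)C(O[Li])(c1ccc(OC)c(O[Si](C(C)C)(C(C)C)C(C)C)c1)C1CO[C@H](c2ccc(OC)c(O[Si](C(C)C)(C(C)C)C(C)C)c2)[C@H]1CO[Si](C)(C)C(C)(C)C | intermediate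
20 | {(2S,3R)-3-[(tert-butyldimethylsilyloxy)methyl]-2-ArT-tetrahydrofuran-4-yl}(ArT)methanone, both C4 epimers | O=C(c1ccc(OC)c(O[Si](C(C)C)(C(C)C)C(C)C)c1)C1CO[C@H](c2ccc(OC)c(O[Si](C(C)C)(C(C)C)C(C)C)c2)[C@H]1CO[Si](C)(C)C(C)(C)C | intermediate
21 | {(2S,3R,4S)-3-[(tert-butyldimethylsilyloxy)methyl]-2-ArT-tetrahydrofuran-4-yl}(ArT)methanone, all-trans | O=C(c1ccc(OC)c(O[Si](C(C)C)(C(C)C)C(C)C)c1)[C@@H]1CO[C@H](c2ccc(OC)c(O[Si](C(C)C)(C(C)C)C(C)C)c2)[C@H]1CO[Si](C)(C)C(C)(C)C | intermediate
22 | (3-hydroxy-4-methoxyphenyl)[(2S,3R,4S)-2-(3-hydroxy-4-methoxyphenyl)-3-(hydroxymethyl)tetrahydrofuran-4-yl]methanone, all-trans | COc1ccc(C(=O)[C@@H]2CO[C@H](c3ccc(OC)c(O)c3)[C@H]2CO)cc1O | target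

## Step count and least certain steps

Total: 11 steps. Longest linear sequence: 10 steps (steps 1–7 and 9–11, from isovanillin 1); step 8 is a one-step branch.

**Step 7 (key step).** Most likely to go wrong: slow or incomplete capture of ketene 14 by the weakly basic, volatile hydroxylamine, so that the ketene dimerizes or is hydrolyzed. Insertion of the excited diazo ketone into the N–H bond, or a 1,2-hydrogen shift from C6 (which would merely return enone 8), may accompany this. Fallback: set out from 12 and irradiate at the same wavelength in methanol as solvent, the classical form of the ring contraction with the trap in vast excess. This gives methyl (2S,3R)-3-[(tert-butyldimethylsilyloxy)methyl]-2-ArT-tetrahydrofuran-4-carboxylate (both C4 epimers) F1. Treating the ester with MeNHOMe·HCl and i-PrMgCl in THF at −20 °C converts it into the N-methoxy-N-methylamide and comes back to the route at 15.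

**Step 3.** Most likely to go wrong: opening of dienolate 6 before it meets the electrophile. The ring oxygen is β to the enolate carbon and would leave as a stabilized vinylogous carboxylate, and the dienolate is formally a 2H-pyran that can open electrocyclically; this would also erode C2. Multiple addition of formaldehyde is a second risk. Fallback: set out from 5 and enolize softly with Me3SiOTf and Et3N in CH2Cl2 at 0 °C, which gives (S)-2-ArT-4-(trimethylsilyloxy)-2H-pyran F2 without any metal dienolate. A Mukaiyama aldol reaction with aqueous formaldehyde catalyzed by Yb(OTf)3 in THF–H2O at rt comes back at 7.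

**Step 6.** Most likely to go wrong: loss of regiocontrol in the enolization. Partial deprotonation at C3 would place the diazo group on the wrong side, expose the β-silyloxy group to elimination and erode the C3 configuration. Fallback: set out from enone 8 and generate enolate 10 regiospecifically by conjugate reduction with LiBH(s-Bu)3 in THF at −78 °C. Acylate it in the same flask with CF3CO2CH2CF3 to 11 and carry it through the same diazo transfer, coming back at 12. No compound outside the compound list is made (F0).

**Step 10.** Most likely to go wrong: incomplete equilibration, or competing ring opening by β-elimination of O1 under prolonged base, which would leave the C4 epimers unresolved. Fallback: set out from 15 and reduce with i-Bu2AlH in THF at −78 °C to the epimeric aldehydes (2S,3R)-3-[(tert-butyldimethylsilyloxy)methyl]-2-ArT-tetrahydrofuran-4-carbaldehyde F3. Their far more acidic α-hydrogen should equilibrate with Et3N in CH2Cl2 at rt to the all-trans aldehyde (2S,3R,4S)-3-[(tert-butyldimethylsilyloxy)methyl]-2-ArT-tetrahydrofuran-4-carbaldehyde F4. Addition of aryllithium 18 in THF at −78 °C gives the carbinols {(2S,3R,4S)-3-[(tert-butyldimethylsilyloxy)methyl]-2-ArT-tetrahydrofuran-4-yl}(ArT)methanol (both carbinol epimers) F5. Oxidation with Dess–Martin periodinane and NaHCO3 in CH2Cl2 comes back at 21.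

## Further compounds

F1 | step 7 | methyl (2S,3R)-3-[(tert-butyldimethylsilyloxy)methyl]-2-ArT-tetrahydrofuran-4-carboxylate, both C4 epimers | COC(=O)C1CO[C@H](c2ccc(OC)c(O[Si](C(C)C)(C(C)C)C(C)C)c2)[C@H]1CO[Si](C)(C)C(C)(C)C
F2 | step 3 | (S)-2-ArT-4-(trimethylsilyloxy)-2H-pyran | C[Si](C)(C)OC1=C[C@@H](c2ccc(OC)c(O[Si](C(C)C)(C(C)C)C(C)C)c2)OC=C1
F0 | step 6 | none | none
F3 | step 10 | (2S,3R)-3-[(tert-butyldimethylsilyloxy)methyl]-2-ArT-tetrahydrofuran-4-carbaldehyde, both C4 epimers | O=CC1CO[C@H](c2ccc(OC)c(O[Si](C(C)C)(C(C)C)C(C)C)c2)[C@H]1CO[Si](C)(C)C(C)(C)C
F4 | step 10 | (2S,3R,4S)-3-[(tert-butyldimethylsilyloxy)methyl]-2-ArT-tetrahydrofuran-4-carbaldehyde, all-trans | O=C[C@@H]1CO[C@H](c2ccc(OC)c(O[Si](C(C)C)(C(C)C)C(C)C)c2)[C@H]1CO[Si](C)(C)C(C)(C)C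
F5 | step 10 | {(2S,3R,4S)-3-[(tert-butyldimethylsilyloxy)methyl]-2-ArT-tetrahydrofuran-4-yl}(ArT)methanol, both carbinol epimers | OC(c1ccc(OC)c(O[Si](C(C)C)(C(C)C)C(C)C)c1)[C@@H]1CO[C@H](c2ccc(OC)c(O[Si](C(C)C)(C(C)C)C(C)C)c2)[C@H]1CO[Si](C)(C)C(C)(C)C
A1 | alternative 1 | 2-[3-(benzyloxy)-4-methoxyphenyl]-2-hydroxy-3-(benzyloxymethyl)-4-[3-(benzyloxy)-4-methoxybenzoyl]tetrahydrofuran, lactol epimers, 3,4-trans | OC1(c2ccc(OC)c(OCc3ccccc3)c2)OC[C@@H](C(=O)c2ccc(OC)c(OCc3ccccc3)c2)[C@@H]1COCc1ccccc1
A2 | alternative 1 | trans-4-(benzyloxymethyl)-N-methoxy-N-methyl-5-oxotetrahydrofuran-3-carboxamide, configured as in the target | O=C1OC[C@@H](C(=O)N(C)OC)[C@@H]1COCc1ccccc1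
A3 | alternative 1 | [3-(benzyloxy)-4-methoxyphenyl]lithium | [Li]c1ccc(OC)c(OCc2ccccc2)c1
A4 | alternative 2 | cis-fused siloxane: 2-aryl tetrahydrofuran with a C3–CH2–SiMe2–O–CH(aryl)–C4 bridge (aryl = 3-benzyloxy-4-methoxyphenyl) | C[Si]1(C)C[C@@H]2[C@@H](c3ccc(OC)c(OCc4ccccc4)c3)OC[C@@H]2C(c2ccc(OC)c(OCc3ccccc3)c2)O1
A5 | alternative 2 | (bromomethyl)dimethylsilyl ether of [(2S)-2-aryl-2,5-dihydrofuran-4-yl](aryl)methanol (target numbering; aryl = 3-benzyloxy-4-methoxyphenyl; carbinol epimers) | BrC[Si](C)(C)OC(c1ccc(OC)c(OCc2ccccc2)c1)C1=C[C@@H](c2ccc(OC)c(OCc3ccccc3)c2)OC1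
A6 | alternative 3 | all-trans 2-[3-(benzyloxy)-4-methoxyphenyl]-3-(benzyloxymethyl)-4-formyltetrahydrofuran (target numbering) | O=C[C@@H]1CO[C@H](c2ccc(OC)c(OCc3ccccc3)c2)[C@H]1COCc1ccccc1
A7 | alternative 3 | (4R)-2-[3-(benzyloxy)-4-methoxyphenyl]-4-[(E)-3-(benzyloxy)prop-1-enyl]-1,3-dioxolane, acetal epimers | c1ccccc1COC/C=C/[C@@H]1COC(c2ccc(OC)c(OCc3ccccc3)c2)O1
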